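**Plan**

- Cuts, in retrosynthetic order: the ring B–dienyl bond (Suzuki–Miyaura); C4–C4a of ring C (ketenium Friedel–Crafts closure); the ynol C4–O bond (acetylide oxygenation); the C2–O1 ether bond (Mitsunobu); C2–C3 (ethynyl Grignard addition); the ring B–prenyl bond (arylcopper alkylation).
- Forward order: ring B aldehyde, two-carbon extension to the propargylic alcohol, attachment of silylated ring A through O1, oxygenation of the alkyne terminus, closure of ring C (the only ring formed), dienylation of ring B, desilylation.
- Enabling feature: C4 is a carbonyl carbon bonded to C4a, and ring A is a 1,3,5-trioxygenated benzene whose two carbons ortho to O1 are equivalent. A cationic C4 held on the O1–C2–C3 tether can therefore bond only to C4a and close only the six-membered ring C.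
- Stereochemistry: C2 is the only stereocentre. A lipase resolution delivers the (R)-propargylic alcohol, the Mitsunobu etherification inverts it once, and C2 is a spectator from then on; ring C stays locked as the C4 silyl enol ether until the last step. The E alkene comes from syn hydroboration.

Key step: step 9

Assumption: lipase B from Candida antarctica is taken to show its usual enantiopreference with acetate 10 (aryl as the large group, ethynyl as the medium group), which makes the (R)-ester the reactive one.

**Route**

Step 1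
Reactants: 1 3,5-dibromo-4-hydroxybenzaldehyde
Product: 2 3,5-dibromo-4-methoxybenzaldehyde
Conditions: MeI, K2CO3, DMF, 40 °C
Reagents that add atoms: iodomethane, CI
Why: Williamson O-methylation of the acidic, doubly ortho-brominated phenol through its potassium phenoxide should go cleanly because the molecule offers no other nucleophilic site.

Step 2
Reactants: 2 3,5-dibromo-4-methoxybenzaldehyde
Product: 3 2-(3,5-dibromo-4-methoxyphenyl)-1,3-dioxolane
Conditions: HOCH2CH2OH, p-TsOH (cat.), toluene, reflux, azeotropic removal of water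
Reagents that add atoms: ethylene glycol, OCCO
Why: Acid-catalysed acetalisation, driven by removal of water, masks the aldehyde against the organolithium chemistry of the next step.

Step 3
Reactants: 3 2-(3,5-dibromo-4-methoxyphenyl)-1,3-dioxolane; 4 1-bromo-3-methylbut-2-ene
Product: 8 3-bromo-4-methoxy-5-(3-methylbut-2-enyl)benzaldehyde, via aryllithium 5 (not isolated), via arylcopper 6 (not isolated), via prenylated dioxolane 7 (not isolated)
Conditions: n-BuLi (1.0 equiv), THF, −78 °C; CuBr·SMe2, −78 → −40 °C; 4, −40 → 0 °C; then 2 M HCl, THF, rt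
Reagents that add atoms: water, O
Why: Bromine–lithium exchange should stop after one bromine because a second exchange would build a dianion, the arylcopper formed by transmetalation alkylates prenyl bromide at its primary carbon (copper-mediated allylic substitution), and the acidic work-up hydrolyses the dioxolane back to the aldehyde.

Step 4
Reactants: 8 3-bromo-4-methoxy-5-(3-methylbut-2-enyl)benzaldehyde
Product: 10 rac-1-[3-bromo-4-methoxy-5-(3-methylbut-2-enyl)phenyl]prop-2-ynyl acetate, via bromomagnesium alkoxide 9 (not isolated)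
Conditions: HC≡CMgBr, THF, 0 °C; then Ac2O, DMAP (cat.), 0 °C → rt
Reagents that add atoms: ethynylmagnesium bromide, C#C[Mg]Br; acetic anhydride, CC(=O)OC(C)=O
Why: Grignard 1,2-addition to the aldehyde followed by O-acylation of the magnesium alkoxide in the same flask should give the racemic propargylic acetate, the aryl bromide being inert to an alkynyl Grignard reagent.

Step 5
Reactants: 10 rac-1-[3-bromo-4-methoxy-5-(3-methylbut-2-enyl)phenyl]prop-2-ynyl acetate
Product: 11 (R)-1-[3-bromo-4-methoxy-5-(3-methylbut-2-enyl)phenyl]prop-2-yn-1-ol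
Conditions: Novozym 435 (immobilised Candida antarctica lipase B), n-BuOH, MTBE, 35 °C, stopped near half conversion
Reagents that add atoms: none
Why: Lipase-catalysed transesterification is used as a kinetic resolution: the enzyme seats the aryl ring in its large pocket and the slim ethynyl group in its medium pocket, so only the (R)-acetate should be cleaved, which sets C2 as R in the alcohol, while the (S)-acetate stays behind and is separated (at most half of the material is used).

Step 6
Reactants: 12 phloroglucinol
Product: 13 3,5-bis(triisopropylsilyloxy)phenol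
Conditions: TIPSCl (2.0 equiv), imidazole, DMF, 0 °C → rt
Reagents that add atoms: chlorotriisopropylsilane, CC(C)[Si](Cl)(C(C)C)C(C)C
Why: Imidazole-promoted O-silylation of the threefold symmetric triol with two equivalents of silyl chloride should give the bis-silyl ether as the main component of a statistical mixture, from which the mono- and tris-silyl ethers are removed by chromatography.

Step 7
Reactants: 11 (R)-1-[3-bromo-4-methoxy-5-(3-methylbut-2-enyl)phenyl]prop-2-yn-1-ol; 13 3,5-bis(triisopropylsilyloxy)phenol
Product: 14 (S)-1-[3-bromo-4-methoxy-5-(3-methylbut-2-enyl)phenyl]prop-2-ynyl 3,5-bis(triisopropylsilyloxy)phenyl ether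
Conditions: PPh3, DIAD, toluene, −20 → 0 °C
Reagents that add atoms: none
Why: In this Mitsunobu etherification the phenoxide displaces the oxyphosphonium group by SN2 with inversion, turning the (R)-carbinol into the (S)-ether, and ionisation is disfavoured because the ring B methoxy group is twisted out of conjugation by its two ortho neighbours and the bromine is electron-withdrawing.

Step 8
Reactants: 14 (S)-1-[3-bromo-4-methoxy-5-(3-methylbut-2-enyl)phenyl]prop-2-ynyl 3,5-bis(triisopropylsilyloxy)phenyl ether
Product: 17 (R)-1-[3-bromo-4-methoxy-5-(3-methylbut-2-enyl)phenyl]-3-(triisopropylsilyloxy)prop-2-ynyl 3,5-bis(triisopropylsilyloxy)phenyl ether, via lithium acetylide 15 (not isolated), via lithium ynolate 16 (not isolated)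
Conditions: LiN(SiMe3)2, THF, −78 °C; LiOOt-Bu (from t-BuOOH and LiN(SiMe3)2), −78 → −10 °C; TIPSOTf, −78 °C
Reagents that add atoms: tert-butyl hydroperoxide, CC(C)(C)OO; triisopropylsilyl trifluoromethanesulfonate, CC(C)[Si](OS(=O)(=O)C(F)(F)F)(C(C)C)C(C)C
Why: Oxygen transfer from lithium tert-butyl peroxide to the lithium acetylide should give the ynolate, which the bulky silyl triflate captures on oxygen (acetylide oxygenation then O-silylation); the amide base leaves the aryl bromide alone and no bond to C2 is touched, the descriptor becoming R only because the oxygenated alkyne now outranks the aryl group.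

Step 9
Reactants: 17 (R)-1-[3-bromo-4-methoxy-5-(3-methylbut-2-enyl)phenyl]-3-(triisopropylsilyloxy)prop-2-ynyl 3,5-bis(triisopropylsilyloxy)phenyl ether
Product: 19 (S)-2-[3-bromo-4-methoxy-5-(3-methylbut-2-enyl)phenyl]-4,5,7-tris(triisopropylsilyloxy)-2H-chromene, via silyl ketenium triflimide 18 (not isolated)
Conditions: HNTf2 (5 mol %), CH2Cl2, −78 → −40 °C; then Et3N
Reagents that add atoms: none
Why: The acid protonates the electron-rich siloxyalkyne at C3 to give silyl ketenium ion 18, whose sp carbon C4 is attacked by the ring A carbon ortho to O1, and loss of the arenium proton returns the acid and leaves C4 as its silyl enol ether. The closest known reaction is the Brønsted-acid-catalysed carbocyclisation of arene-tethered siloxyalkynes to tetralone silyl enol ethers, here with an ether oxygen in place of a methylene group of the tether. Ring C closes as a six-membered Friedel–Crafts ring, 6-endo-dig with respect to the C3≡C4 bond. No stereocentre is formed, and C2 keeps its four bonds, so the S configuration of 19 follows directly from 17. The step needs protonation at C3 in preference to the prenyl alkene and to O1, with survival of the benzylic, propargylic C2–O1 bond: the ketene-acetal-like alkyne is by far the most basic π system, the acid is catalytic and cold, and the twisted methoxy group and the bromine of ring B make a C2 cation poor. The regiochemistry is fixed by the substrate, since the two carbons ortho to O1 are equivalent and the para carbon cannot reach C4.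

Step 10
Reactants: 20 2-methylbut-1-en-3-yne
Product: 21 (E)-4,4,5,5-tetramethyl-2-(3-methylbuta-1,3-dienyl)-1,3,2-dioxaborolane
Conditions: HBpin, Cp2Zr(H)Cl (5 mol %), Et3N (10 mol %), CH2Cl2, rt, sealed vessel (20 in excess)
Reagents that add atoms: pinacolborane, CC1(C)OBOC1(C)C
Why: Zirconium-catalysed syn hydroboration of the terminal alkyne should place boron on the terminal carbon and give the E alkenylboronate, the 1,1-disubstituted alkene reacting much more slowly.

Step 11
Reactants: 19 (S)-2-[3-bromo-4-methoxy-5-(3-methylbut-2-enyl)phenyl]-4,5,7-tris(triisopropylsilyloxy)-2H-chromene; 21 (E)-4,4,5,5-tetramethyl-2-(3-methylbuta-1,3-dienyl)-1,3,2-dioxaborolane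
Product: 22 (S)-2-[4-methoxy-3-[(E)-3-methylbuta-1,3-dienyl]-5-(3-methylbut-2-enyl)phenyl]-4,5,7-tris(triisopropylsilyloxy)-2H-chromene
Conditions: Pd(OAc)2 (3 mol %), SPhos (6 mol %), K3PO4, THF/H2O, 40 °C, dark
Reagents that add atoms: none
Why: Suzuki–Miyaura coupling of the aryl bromide with the alkenylboronate should proceed with retention of the E geometry, the phosphate base being harmless because C4 is a silyl enol ether and ring C cannot open at C2–O1, and the mild temperature and exclusion of light guard against electrocyclic opening of the 2H-chromene.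

Step 12
Reactants: 22 (S)-2-[4-methoxy-3-[(E)-3-methylbuta-1,3-dienyl]-5-(3-methylbut-2-enyl)phenyl]-4,5,7-tris(triisopropylsilyloxy)-2H-chromene
Product: 23 (S)-5,7-dihydroxy-2-[4-methoxy-3-[(E)-3-methylbuta-1,3-dienyl]-5-(3-methylbut-2-enyl)phenyl]chroman-4-one
Conditions: TBAF, AcOH, THF, 0 °C → rt
Reagents that add atoms: none
Why: Fluoride-mediated desilylation should remove both aryl silyl ethers and the enol silyl ether, with acetic acid protonating the phenoxides and the C4 enolate as they form so that the flavanone does not open to the chalcone by retro-oxa-Michael reaction and C2 stays S.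

**Compound list**

1 | 3,5-dibromo-4-hydroxybenzaldehyde | O=Cc1cc(Br)c(O)c(Br)c1 | starting material
2 | 3,5-dibromo-4-methoxybenzaldehyde | O=Cc1cc(Br)c(OC)c(Br)c1 | intermediate
3 | 2-(3,5-dibromo-4-methoxyphenyl)-1,3-dioxolane | COc1c(Br)cc(C2OCCO2)cc1Br | intermediate
4 | 1-bromo-3-methylbut-2-ene (prenyl bromide) | CC(C)=CCBr | starting material
5 | 2-(3-bromo-5-lithio-4-methoxyphenyl)-1,3-dioxolane (aryllithium) | [Li]c1cc(C2OCCO2)cc(Br)c1OC | intermediate
6 | [3-bromo-5-(1,3-dioxolan-2-yl)-2-methoxyphenyl]copper (arylcopper) | [Cu]c1cc(C2OCCO2)cc(Br)c1OC | intermediate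
7 | 2-[3-bromo-4-methoxy-5-(3-methylbut-2-enyl)phenyl]-1,3-dioxolane | CC(C)=CCc1cc(C2OCCO2)cc(Br)c1OC | intermediate
8 | 3-bromo-4-methoxy-5-(3-methylbut-2-enyl)benzaldehyde | O=Cc1cc(Br)c(OC)c(CC=C(C)C)c1 | intermediate
9 | bromomagnesium 1-[3-bromo-4-methoxy-5-(3-methylbut-2-enyl)phenyl]prop-2-yn-1-olate (racemic) | Br[Mg]OC(C#C)c1cc(Br)c(OC)c(CC=C(C)C)c1 | intermediate
10 | rac-1-[3-bromo-4-methoxy-5-(3-methylbut-2-enyl)phenyl]prop-2-ynyl acetate | CC(=O)OC(C#C)c1cc(Br)c(OC)c(CC=C(C)C)c1 | intermediate
11 | (R)-1-[3-bromo-4-methoxy-5-(3-methylbut-2-enyl)phenyl]prop-2-yn-1-ol | Brc1cc([C@H](O)C#C)cc(CC=C(C)C)c1OC | intermediate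
12 | phloroglucinol (benzene-1,3,5-triol) | Oc1cc(O)cc(O)c1 | starting material
13 | 3,5-bis(triisopropylsilyloxy)phenol | Oc1cc(O[Si](C(C)C)(C(C)C)C(C)C)cc(O[Si](C(C)C)(C(C)C)C(C)C)c1 | intermediate
14 | (S)-1-[3-bromo-4-methoxy-5-(3-methylbut-2-enyl)phenyl]prop-2-ynyl 3,5-bis(triisopropylsilyloxy)phenyl ether | Brc1cc([C@@H](Oc2cc(O[Si](C(C)C)(C(C)C)C(C)C)cc(O[Si](C(C)C)(C(C)C)C(C)C)c2)C#C)cc(CC=C(C)C)c1OC | intermediate
15 | lithium acetylide of 14 (C2 configuration unchanged) | Brc1cc([C@@H](Oc2cc(O[Si](C(C)C)(C(C)C)C(C)C)cc(O[Si](C(C)C)(C(C)C)C(C)C)c2)C#C[Li])cc(CC=C(C)C)c1OC | intermediate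
16 | lithium ynolate from 15 (C2 configuration unchanged) | Brc1cc([C@@H](Oc2cc(O[Si](C(C)C)(C(C)C)C(C)C)cc(O[Si](C(C)C)(C(C)C)C(C)C)c2)C#CO[Li])cc(CC=C(C)C)c1OC | intermediate
17 | (R)-1-[3-bromo-4-methoxy-5-(3-methylbut-2-enyl)phenyl]-3-(triisopropylsilyloxy)prop-2-ynyl 3,5-bis(triisopropylsilyloxy)phenyl ether | Brc1cc([C@@H](Oc2cc(O[Si](C(C)C)(C(C)C)C(C)C)cc(O[Si](C(C)C)(C(C)C)C(C)C)c2)C#CO[Si](C(C)C)(C(C)C)C(C)C)cc(CC=C(C)C)c1OC | intermediate
18 | O-triisopropylsilyl ketenium ion from C3 protonation of 17, as its triflimide salt | Brc1cc([C@@H](Oc2cc(O[Si](C(C)C)(C(C)C)C(C)C)cc(O[Si](C(C)C)(C(C)C)C(C)C)c2)C=C=[O+][Si](C(C)C)(C(C)C)C(C)C)cc(CC=C(C)C)c1OC.FC(F)(F)S(=O)(=O)[N-]S(=O)(=O)C(F)(F)F | intermediate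
19 | (S)-2-[3-bromo-4-methoxy-5-(3-methylbut-2-enyl)phenyl]-4,5,7-tris(triisopropylsilyloxy)-2H-chromene | Brc1cc([C@@H]2C=C(O[Si](C(C)C)(C(C)C)C(C)C)c3c(O[Si](C(C)C)(C(C)C)C(C)C)cc(O[Si](C(C)C)(C(C)C)C(C)C)cc3O2)cc(CC=C(C)C)c1OC | intermediate
20 | 2-methylbut-1-en-3-yne | C=C(C)C#C | starting material
21 | (E)-4,4,5,5-tetramethyl-2-(3-methylbuta-1,3-dienyl)-1,3,2-dioxaborolane | C=C(C)/C=C/B1OC(C)(C)C(C)(C)O1 | intermediate
22 | (S)-2-[4-methoxy-3-[(E)-3-methylbuta-1,3-dienyl]-5-(3-methylbut-2-enyl)phenyl]-4,5,7-tris(triisopropylsilyloxy)-2H-chromene | C=C(C)/C=C/c1cc([C@@H]2C=C(O[Si](C(C)C)(C(C)C)C(C)C)c3c(O[Si](C(C)C)(C(C)C)C(C)C)cc(O[Si](C(C)C)(C(C)C)C(C)C)cc3O2)cc(CC=C(C)C)c1OC | intermediate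
23 | (S)-5,7-dihydroxy-2-[4-methoxy-3-[(E)-3-methylbuta-1,3-dienyl]-5-(3-methylbut-2-enyl)phenyl]chroman-4-one | C=C(C)/C=C/c1cc([C@@H]2CC(=O)c3c(O)cc(O)cc3O2)cc(CC=C(C)C)c1OC | target

**Step count**

Total: 12 steps. Longest linear sequence: 10 steps (steps 1–5, 7–9, 11 and 12); steps 6 and 10 are side branches.

**Steps most likely to fail**

Step 9 (ring C closure). The acid may protonate O1 instead of C3 and heterolyse the benzylic, propargylic C2–O1 bond, a process the electron-releasing siloxyalkyne can assist. The prenyl alkene may also be protonated, or the bulky silyloxy group beside the reacting ring A carbon may slow capture of the ketenium ion until it is lost to oligomerisation. The fallback sets out again from 17 and activates the alkyne by π-coordination in place of a proton: gold-catalysed 6-endo hydroarylation of the aryl propargyl ether (Ph3PAuNTf2, CH2Cl2, 0 °C), an established way from aryl propargyl ethers to 2H-chromenes that needs no free strong acid. The polarised siloxyalkyne should again be attacked at C4, and protodeauration at C3 comes back to the route at 19. No new compound is made on the way (F0). Should this also fail, the acylation sequence given for step 8 forms the same C4–C4a bond without a siloxyalkyne.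

Step 8 (oxygenation of the alkyne terminus). Oxygen transfer from the peroxide to the acetylide may stay incomplete, the peroxide may attack the aryl silyl ethers, or the ynolate may expel the ring A aryloxide from C2 while the mixture is warmed. The fallback sets out from 14 and gives up the siloxyalkyne in favour of a classical acylation.
- Ruthenium-catalysed anti-Markovnikov hydration of the terminal alkyne (CpRu(MeCN)3PF6, 5,5'-bis(trifluoromethyl)-2,2'-bipyridine, NMP/H2O, rt) should give (S)-3-[3,5-bis(triisopropylsilyloxy)phenoxy]-3-[3-bromo-4-methoxy-5-(3-methylbut-2-enyl)phenyl]propanal F1.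
- Pinnick oxidation (NaClO2, NaH2PO4, 2-methylbut-2-ene, t-BuOH/H2O) leads to (S)-3-[3,5-bis(triisopropylsilyloxy)phenoxy]-3-[3-bromo-4-methoxy-5-(3-methylbut-2-enyl)phenyl]propanoic acid F2.
- Intramolecular Friedel–Crafts acylation of ring A with trifluoroacetic anhydride (CH2Cl2, 0 °C) closes ring C to (S)-2-[3-bromo-4-methoxy-5-(3-methylbut-2-enyl)phenyl]-5,7-bis(triisopropylsilyloxy)chroman-4-one F3.
- Soft enolisation (TIPSOTf, Et3N, CH2Cl2, 0 °C) masks the ketone again and comes back to the route at 19, so that the base-mediated coupling of step 11 can follow unchanged.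

Step 7 (Mitsunobu etherification). The oxyphosphonium ion at the benzylic, propargylic carbon may ionise in part, which would erode the enantiomeric purity, or the phenoxide may attack the alkyne terminus and give an allenyl ether. The fallback sets out from 8 and makes the C2–O1 bond and the stereocentre in one catalytic step. Ethynylmagnesium bromide is added as in step 4, and alkoxide 9 is quenched with methyl chloroformate to give rac-1-[3-bromo-4-methoxy-5-(3-methylbut-2-enyl)phenyl]prop-2-ynyl methyl carbonate F4. Copper-catalysed enantioselective propargylic etherification with phenol 13 then proceeds through a copper allenylidene (CuOTf·1/2C6H6, a chiral pybox ligand in the enantiomer that leads to the S ether, i-Pr2NEt, MeOH, −20 °C). It comes back to the route at 14 and makes step 5 unnecessary. C-alkylation of the electron-rich ring A would have to be watched.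

Further compounds

F0 | step 9 | none | none
F1 | step 8 | (S)-3-[3,5-bis(triisopropylsilyloxy)phenoxy]-3-[3-bromo-4-methoxy-5-(3-methylbut-2-enyl)phenyl]propanal | Brc1cc([C@@H](Oc2cc(O[Si](C(C)C)(C(C)C)C(C)C)cc(O[Si](C(C)C)(C(C)C)C(C)C)c2)CC=O)cc(CC=C(C)C)c1OC
F2 | step 8 | (S)-3-[3,5-bis(triisopropylsilyloxy)phenoxy]-3-[3-bromo-4-methoxy-5-(3-methylbut-2-enyl)phenyl]propanoic acid | Brc1cc([C@@H](Oc2cc(O[Si](C(C)C)(C(C)C)C(C)C)cc(O[Si](C(C)C)(C(C)C)C(C)C)c2)CC(=O)O)cc(CC=C(C)C)c1OC
F3 | step 8 | (S)-2-[3-bromo-4-methoxy-5-(3-methylbut-2-enyl)phenyl]-5,7-bis(triisopropylsilyloxy)chroman-4-one | Brc1cc([C@@H]2CC(=O)c3c(O[Si](C(C)C)(C(C)C)C(C)C)cc(O[Si](C(C)C)(C(C)C)C(C)C)cc3O2)cc(CC=C(C)C)c1OC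
F4 | step 7 | rac-1-[3-bromo-4-methoxy-5-(3-methylbut-2-enyl)phenyl]prop-2-ynyl methyl carbonate | COC(=O)OC(C#C)c1cc(Br)c(OC)c(CC=C(C)C)c1
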